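**Retrosynthetic overview**

1. The aryl ether is made last, from the C11 neopentyl alcohol and umbelliferone (Mitsunobu).
2. The 8α-methyl comes from Me2CuLi addition to a Δ7-6-ketone of the trans-decalin; the C6 oxygen is installed by Shapiro reaction of the C8 ketone plus allylic oxidation and is then removed.
3. The C9 quaternary centre and the trans ring fusion (C10) come from Li/NH3 reductive alkylation of the Δ9(10)-8-enone with BnOCH2Cl, which supplies C11.
4. Ring A is built onto ring B by Robinson annulation with ethyl vinyl ketone; the key step is an enantioselective Michael addition that breaks the symmetry of 2,3-dimethylcyclohexane-1,4-dione and fixes C5.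
5. Ring B comes first, by Birch reduction and hydrolysis of 1,4-dimethoxy-2,3-dimethylbenzene; ring order is B, then A.

Assumption: locants follow drimane-type numbering (C5/C10 ring-fusion carbons, C3 ketone, methyls on C4, C5, C8, C9, C11 = CH2O carbon on C9); β is the face of the C5 methyl, "trans-decalin" means 5β-Me/10α-H; C4 stays epimerisable until step 9 and is drawn throughout in its final 4β form.

**Step 1**
Reactants: 1 1,4-dimethoxy-2,3-dimethylbenzene
Product: 3 2,3-dimethylcyclohexane-1,4-dione (cis/trans mixture), via 1,4-dimethoxy-2,3-dimethylcyclohexa-1,4-diene 2 (not isolated)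
Conditions: Li, NH3(l), t-BuOH, THF, −78 to −33 °C; then 1 M HCl, THF, 20 °C
Reagents that add atoms: water (O)
Why: Birch reduction of the electron-rich arene gives the 1,4-dihydro bis(enol ether), and acid hydrolysis unmasks the symmetric diketone, whose two methine centres are not fixed because they epimerise through the enols.

**Step 2**
Reactants: 3 2,3-dimethylcyclohexane-1,4-dione; 4 ethyl vinyl ketone; 5 (R)-1-phenylethylamine
Product: 8 (4aR,5R)-1,4a,5-trimethyl-4,4a,7,8-tetrahydronaphthalene-2,6(3H,5H)-dione, via imine 6 (not isolated), via triketone 7 (not isolated)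
Conditions: TsOH (cat.), toluene, reflux, −H2O; THF, 40 °C; 20% aq AcOH, 20 °C; then NaOMe, MeOH, 60 °C
Reagents that add atoms: none
Why: d'Angelo chiral-imine Michael addition followed by Robinson aldol condensation: the secondary enamine of either (equivalent) carbonyl attacks the enone through its more substituted carbon on the face away from the phenyl group, which breaks the symmetry of the dione and sets the C5 quaternary centre (5β-Me; the (R)-amine is chosen by analogy with 2-methylcyclohexanone, the (S)-amine would give the enantiomer), while the still-enolisable C4 methine funnels into one diastereomer.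

**Step 3**
Reactants: 8 (4aR,5R)-1,4a,5-trimethyl-4,4a,7,8-tetrahydronaphthalene-2,6(3H,5H)-dione
Product: 9 3,3-(ethylenedioxy)-4β,5β,9-trimethyldecal-9(10)-en-8-one
Conditions: HOCH2CH2OH, TsOH (cat.), benzene, reflux (Dean–Stark)
Reagents that add atoms: ethylene glycol (OCCO)
Why: Acid-catalysed ketalisation is selective for the saturated C3 ketone over the conjugated C8 enone, as with Wieland–Miescher-type diketones, and touches no fixed stereocentre.

**Step 4**
Reactants: 9 3,3-(ethylenedioxy)-4β,5β,9-trimethyldecal-9(10)-en-8-one; 10 benzyl chloromethyl ether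
Product: 12 9α-(benzyloxymethyl)-3,3-(ethylenedioxy)-4β,5β,9β-trimethyl-trans-decalin-8-one, via lithium enolate 11 (not isolated)
Conditions: Li, NH3(l), t-BuOH (1 equiv), THF, −78 °C; isoprene; NH3 evaporated; then 10, THF, −78 to 0 °C
Reagents that add atoms: none
Why: Stork reductive alkylation: dissolving-metal reduction protonates C10 axially to give the trans ring fusion (10α-H) and a regiodefined C8(9) enolate, which is C-alkylated on the α face, away from the axial 5β-methyl, setting C9 (Me β, CH2O α).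

**Step 5**
Reactants: 12 9α-(benzyloxymethyl)-3,3-(ethylenedioxy)-4β,5β,9β-trimethyl-trans-decalin-8-one
Product: 14 9α-(benzyloxymethyl)-3,3-(ethylenedioxy)-4β,5β,9β-trimethyl-trans-decal-7-ene, via arenesulfonylhydrazone 13 (not isolated)
Conditions: 2,4,6-(i-Pr)3C6H2SO2NHNH2, THF, 20 °C; then n-BuLi, −78 to 0 °C; H2O
Reagents that add atoms: none
Why: Shapiro reaction: the hydrazone dianion can only form towards C7 (C9 is quaternary), loss of sulfinate and N2 gives the C8 vinyllithium, and protonation gives the Δ7 alkene without touching a stereocentre.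

**Step 6**
Reactants: 14 9α-(benzyloxymethyl)-3,3-(ethylenedioxy)-4β,5β,9β-trimethyl-trans-decal-7-ene
Product: 16 9α-(benzyloxymethyl)-3,3-(ethylenedioxy)-4β,5β,9β-trimethyl-trans-decal-7-en-6-one, via allylic alcohol 15 (not isolated)
Conditions: SeO2 (cat.), t-BuOOH, CH2Cl2, 20 °C; then Dess–Martin periodinane, NaHCO3, CH2Cl2, 20 °C
Reagents that add atoms: tert-butyl hydroperoxide (CC(C)(C)OO)
Why: Selenium dioxide allylic oxidation (ene reaction, then [2,3]-sigmatropic shift) oxygenates C6, the only allylic CH2, without moving the double bond, and Dess–Martin oxidation gives the enone; the C6 carbinol configuration is irrelevant.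

**Step 7**
Reactants: 16 9α-(benzyloxymethyl)-3,3-(ethylenedioxy)-4β,5β,9β-trimethyl-trans-decal-7-en-6-one
Product: 17 9α-(benzyloxymethyl)-3,3-(ethylenedioxy)-4β,5β,8α,9β-tetramethyl-trans-decalin-6-one
Conditions: Me2CuLi, Et2O, −40 to 0 °C; aq NH4Cl
Reagents that add atoms: lithium dimethylcuprate ([Li+].C[Cu-]C)
Why: Cuprate conjugate addition delivers methyl to C8 axially and anti to the axial 9β-methyl of the rigid trans-decalin enone, giving 8α-Me/8β-H at a centre that is β to the ketone and cannot epimerise.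

**Step 8**
Reactants: 17 9α-(benzyloxymethyl)-3,3-(ethylenedioxy)-4β,5β,8α,9β-tetramethyl-trans-decalin-6-one
Product: 19 9α-(benzyloxymethyl)-3,3-(ethylenedioxy)-4β,5β,8α,9β-tetramethyl-trans-decalin, via hydrazone 18 (not isolated)
Conditions: N2H4·H2O, KOH, diethylene glycol, 130 then 200 °C
Reagents that add atoms: none
Why: Wolff–Kishner reduction (Huang-Minlon conditions) deletes the C6 carbonyl; the ketal and benzyl ether are base-stable and no stereocentre is enolisable (C5 quaternary, C8 in the β position).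

**Step 9**
Reactants: 19 9α-(benzyloxymethyl)-3,3-(ethylenedioxy)-4β,5β,8α,9β-tetramethyl-trans-decalin
Product: 21 [(1R,2R,4aS,5R,8aR)-1,2,4a,5-tetramethyl-6-oxodecahydronaphthalen-1-yl]methanol, via ketal alcohol 20 (not isolated)
Conditions: H2 (1 atm), Pd/C, EtOAc–MeOH, 20 °C; then 2 M HCl, THF, 40 °C
Reagents that add atoms: water (O)
Why: Hydrogenolysis frees the C11 alcohol, aqueous acid hydrolyses the dioxolane, and acid-catalysed enolisation equilibrates C4 to the equatorial 4β-methyl ketone (cis to the 5β-methyl, as in friedelin-type 3-ketones).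

**Step 10**
Reactants: 21 [(1R,2R,4aS,5R,8aR)-1,2,4a,5-tetramethyl-6-oxodecahydronaphthalen-1-yl]methanol; 22 umbelliferone
Product: 23 7-{[(1R,2R,4aS,5R,8aR)-1,2,4a,5-tetramethyl-6-oxodecahydronaphthalen-1-yl]methoxy}-2H-chromen-2-one
Conditions: n-Bu3P, 1,1'-(azodicarbonyl)dipiperidine, toluene, 80 °C
Reagents that add atoms: none
Why: Mitsunobu etherification: the acidic phenol (pKa about 8) displaces the phosphonium-activated oxygen by SN2 at the C11 methylene, which is not a stereocentre, so the five stereocentres are untouched.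

**Compound list**

1 | 1,4-dimethoxy-2,3-dimethylbenzene | COc1ccc(OC)c(C)c1C | starting material
2 | 1,4-dimethoxy-2,3-dimethylcyclohexa-1,4-diene (racemic) | COC1=C(C)C(C)C(OC)=CC1 | intermediate
3 | 2,3-dimethylcyclohexane-1,4-dione (cis/trans mixture) | CC1C(C)C(=O)CCC1=O | intermediate
4 | ethyl vinyl ketone (pent-1-en-3-one) | C=CC(=O)CC | starting material
5 | (R)-1-phenylethylamine | C[C@@H](N)c1ccccc1 | starting material
6 | mono-imine of 3 with 5 (reacts as its secondary enamine tautomer) | CC1C(C)C(=O)CCC1=N[C@H](C)c1ccccc1 | intermediate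
7 | (2R,3R)-2,3-dimethyl-2-(3-oxopentyl)cyclohexane-1,4-dione | CCC(=O)CC[C@@]1(C)C(=O)CCC(=O)[C@@H]1C | intermediate
8 | (4aR,5R)-1,4a,5-trimethyl-4,4a,7,8-tetrahydronaphthalene-2,6(3H,5H)-dione | CC1=C2CCC(=O)[C@H](C)[C@@]2(C)CCC1=O | intermediate
9 | 3,3-(ethylenedioxy)-4β,5β,9-trimethyldecal-9(10)-en-8-one | CC1=C2CCC3(OCCO3)[C@H](C)[C@@]2(C)CCC1=O | intermediate
10 | benzyl chloromethyl ether | ClCOCc1ccccc1 | starting material
11 | lithium 3,3-(ethylenedioxy)-4β,5β,9-trimethyl-trans-decal-8-en-8-olate | CC1=C(O[Li])CC[C@@]2(C)[C@H]1CCC3(OCCO3)[C@@H]2C | intermediate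
12 | 9α-(benzyloxymethyl)-3,3-(ethylenedioxy)-4β,5β,9β-trimethyl-trans-decalin-8-one | O=C1CC[C@@]2(C)[C@@H](CCC3(OCCO3)[C@@H]2C)[C@]1(C)COCc1ccccc1 | intermediate
13 | 2,4,6-triisopropylbenzenesulfonylhydrazone of 12 | CC(C)c1cc(C(C)C)c(S(=O)(=O)NN=C2CC[C@@]3(C)[C@@H](CCC4(OCCO4)[C@@H]3C)[C@]2(C)COCc2ccccc2)c(C(C)C)c1 | intermediate
14 | 9α-(benzyloxymethyl)-3,3-(ethylenedioxy)-4β,5β,9β-trimethyl-trans-decal-7-ene | C1=CC[C@@]2(C)[C@@H](CCC3(OCCO3)[C@@H]2C)[C@]1(C)COCc1ccccc1 | intermediate
15 | 9α-(benzyloxymethyl)-3,3-(ethylenedioxy)-4β,5β,9β-trimethyl-trans-decal-7-en-6α-ol | C1=C[C@H](O)[C@@]2(C)[C@@H](CCC3(OCCO3)[C@@H]2C)[C@]1(C)COCc1ccccc1 | intermediate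
16 | 9α-(benzyloxymethyl)-3,3-(ethylenedioxy)-4β,5β,9β-trimethyl-trans-decal-7-en-6-one | C1=CC(=O)[C@@]2(C)[C@@H](CCC3(OCCO3)[C@@H]2C)[C@]1(C)COCc1ccccc1 | intermediate
17 | 9α-(benzyloxymethyl)-3,3-(ethylenedioxy)-4β,5β,8α,9β-tetramethyl-trans-decalin-6-one | C[C@@H]1CC(=O)[C@@]2(C)[C@@H](CCC3(OCCO3)[C@@H]2C)[C@]1(C)COCc1ccccc1 | intermediate
18 | hydrazone of 17 | C[C@@H]1CC(=NN)[C@@]2(C)[C@@H](CCC3(OCCO3)[C@@H]2C)[C@]1(C)COCc1ccccc1 | intermediate
19 | 9α-(benzyloxymethyl)-3,3-(ethylenedioxy)-4β,5β,8α,9β-tetramethyl-trans-decalin | C[C@@H]1CC[C@@]2(C)[C@@H](CCC3(OCCO3)[C@@H]2C)[C@]1(C)COCc1ccccc1 | intermediate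
20 | 3,3-(ethylenedioxy)-9α-(hydroxymethyl)-4β,5β,8α,9β-tetramethyl-trans-decalin | C[C@@H]1CC[C@@]2(C)[C@@H](CCC3(OCCO3)[C@@H]2C)[C@]1(C)CO | intermediate
21 | [(1R,2R,4aS,5R,8aR)-1,2,4a,5-tetramethyl-6-oxodecahydronaphthalen-1-yl]methanol | C[C@@H]1CC[C@@]2(C)[C@@H](CCC(=O)[C@@H]2C)[C@]1(C)CO | intermediate
22 | umbelliferone (7-hydroxy-2H-chromen-2-one) | O=c1ccc2ccc(O)cc2o1 | starting material
23 | 7-{[(1R,2R,4aS,5R,8aR)-1,2,4a,5-tetramethyl-6-oxodecahydronaphthalen-1-yl]methoxy}-2H-chromen-2-one | C[C@@H]1CC[C@@]2(C)[C@@H](CCC(=O)[C@@H]2C)[C@]1(C)COc1ccc2ccc(=O)oc2c1 | target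

**Totals and risks**

Total steps: 10. Longest linear sequence: 10 steps (1 to 23).

Step 2 is the most exposed step: the 1,4-dione can form a bis-imine, aromatise oxidatively, or react with low selectivity. The fallback breaks the symmetry with a palladium catalyst instead of a chiral imine. It sets out from 3: t-BuOK and allyl chloroformate give allyl 2,3-dimethyl-4-oxocyclohex-1-en-1-yl carbonate F1; Pd2(dba)3 with (S)-t-Bu-PHOX effects decarboxylative asymmetric allylation to (2R,3R)-2-allyl-2,3-dimethylcyclohexane-1,4-dione F2; cross-metathesis of F2 with 4 (second-generation Hoveyda–Grubbs catalyst, RuCl2(H2IMes)(=CH-C6H4-2-O-i-Pr)) gives (2R,3R)-2,3-dimethyl-2-[(2E)-4-oxohex-2-en-1-yl]cyclohexane-1,4-dione F3; hydrogenation of its C=C bond (H2, Pd/C) returns to the route at 7, which NaOMe cyclises to 8.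

Step 6 may fail because the ene-type oxidation must engage a hindered disubstituted alkene next to a quaternary carbon. The fallback reaches the same enone by a Wharton transposition. It sets out from 12: dehydrogenation with 2-iodoxybenzoic acid (DMSO, 70 °C) gives 9α-(benzyloxymethyl)-3,3-(ethylenedioxy)-4β,5β,9β-trimethyl-trans-decal-6-en-8-one F4; nucleophilic epoxidation (H2O2, NaOH) gives the 6α,7α-epoxy ketone F5; N2H4·H2O with AcOH converts F5 into allylic alcohol 15, where the route is rejoined and Dess–Martin oxidation gives 16.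

Step 10 requires SN2 displacement at a neopentyl carbon flanked by a quaternary centre. The fallback forms the aryl–oxygen bond instead of the alkyl–oxygen bond. It sets out from 20, isolated by leaving out the acid in step 9: Pd-catalysed C–O coupling with commercial 7-bromo-2H-chromen-2-one (Pd2(dba)3, t-BuBrettPhos, Cs2CO3, toluene, 80 °C) gives 7-{[3,3-(ethylenedioxy)-4β,5β,8α,9β-tetramethyl-trans-decalin-9α-yl]methoxy}-2H-chromen-2-one F6, and 2 M HCl in THF removes the dioxolane and equilibrates C4, coming back to the route at 23.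

**Further compounds**

F1 | step 2 | allyl 2,3-dimethyl-4-oxocyclohex-1-en-1-yl carbonate | C=CCOC(=O)OC1=C(C)C(C)C(=O)CC1
F2 | step 2 | (2R,3R)-2-allyl-2,3-dimethylcyclohexane-1,4-dione | C=CC[C@@]1(C)C(=O)CCC(=O)[C@@H]1C
F3 | step 2 | (2R,3R)-2,3-dimethyl-2-[(2E)-4-oxohex-2-en-1-yl]cyclohexane-1,4-dione | CCC(=O)/C=C/C[C@@]1(C)C(=O)CCC(=O)[C@@H]1C
F4 | step 6 | 9α-(benzyloxymethyl)-3,3-(ethylenedioxy)-4β,5β,9β-trimethyl-trans-decal-6-en-8-one | O=C1C=C[C@@]2(C)[C@@H](CCC3(OCCO3)[C@@H]2C)[C@]1(C)COCc1ccccc1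
F5 | step 6 | 9α-(benzyloxymethyl)-6α,7α-epoxy-3,3-(ethylenedioxy)-4β,5β,9β-trimethyl-trans-decalin-8-one | O=C1[C@@H]2O[C@@H]2[C@@]3(C)[C@@H](CCC4(OCCO4)[C@@H]3C)[C@]1(C)COCc1ccccc1
F6 | step 10 | 7-{[3,3-(ethylenedioxy)-4β,5β,8α,9β-tetramethyl-trans-decalin-9α-yl]methoxy}-2H-chromen-2-one | C[C@@H]1CC[C@@]2(C)[C@@H](CCC3(OCCO3)[C@@H]2C)[C@]1(C)COc1ccc2ccc(=O)oc2c1
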